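**Plan**

- Lactone numbering: O1, C2 (C=O), C3, C4 (CO2H-bearing), C5 (chain-bearing); chain carbons C1′–C15′. The retrosynthesis cuts, in this order, the exocyclic C3=CH2 bond, the C5–O1 bond and the C5–C1′ bond; both carboxyl groups are traced back to benzyl-protected CH2OH groups.
- The C5–O1 cut rests on one feature: ring atoms C2, C3, C4 and C5 are a four-carbon chain bridged by O1, that is, a cyclobutanone with one oxygen inserted between its carbonyl carbon and the chain-bearing α-carbon.
- Forward: a C15 aldehyde from ω-pentadecalactone is joined to 3-(benzyloxymethyl)cyclobutanone through its silyl enol ether (aldol addition, dehydration, hydrogenation). The only ring that is formed, the γ-lactone, then arises by ring expansion of the four-membered ketone; the acids and the methylene group come last.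
- Stereochemistry: C4 comes from enantioselective deprotonation of the prochiral cyclobutanone by a chiral lithium amide. C5 is set trans to it by equilibration of the ketone α-carbon and passes through the ring expansion with retention.

Key step: step 8

Assumption: the (R,R)-configured lithium amide is taken to give the (S)-enol ether, by analogy with related 3-substituted cyclobutanones and 4-substituted cyclohexanones; should the sense be opposite, the equally available (S,S)-amine is used and nothing else changes.

**Step 1**
Reactants: 1 ω-pentadecalactone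
Product: 2 pentadecane-1,15-diol
Conditions: LiAlH4, THF, 0 °C → reflux; aqueous NaOH work-up
Reagents that add atoms: none
Why: Lithium aluminium hydride reduction of a lactone to the diol is a standard ester reduction, the macrolactone carries no other reducible group and no stereocentre is involved.

**Step 2**
Reactants: 2 pentadecane-1,15-diol
Product: 3 15-(benzyloxy)pentadecan-1-ol
Conditions: NaH, BnBr, n-Bu4NI (cat.), THF/DMF, 0 °C → rt; diol in excess, recovered
Reagents that add atoms: benzyl bromide, BrCc1ccccc1
Why: Williamson ether synthesis on one alkoxide of a symmetrical diol, where the excess of diol over base and halide should keep double benzylation low.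

**Step 3**
Reactants: 3 15-(benzyloxy)pentadecan-1-ol
Product: 4 15-(benzyloxy)pentadecanal
Conditions: TEMPO (cat.), PhI(OAc)2, CH2Cl2, rt
Reagents that add atoms: none
Why: Oxoammonium (TEMPO) oxidation with PhI(OAc)2 as terminal oxidant should stop at the aldehyde in anhydrous CH2Cl2 and leaves the benzyl ether untouched.

**Step 4**
Reactants: 5 3-(benzyloxymethyl)cyclobutanone
Product: 7 (S)-3-(benzyloxymethyl)-1-(triethylsilyloxy)cyclobut-1-ene, via lithium enolate 6 (not isolated)
Conditions: (R,R)-bis(1-phenylethyl)amine, n-BuLi, THF, −78 → 0 °C; then TESCl and 5 (added last), −100 °C, in situ quench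
Reagents that add atoms: chlorotriethylsilane, CC[Si](Cl)(CC)CC
Why: Enantioselective deprotonation of a prochiral ketone by a C2-symmetric chiral lithium amide under in situ silyl quench, a known desymmetrisation of 3-substituted cyclobutanones, should remove a proton from one of the two enantiotopic α-methylene groups, which makes C3 a stereocentre of (S) configuration, while immediate O-silylation of enolate 6 prevents proton exchange and self-aldol.

**Step 5**
Reactants: 7 (S)-3-(benzyloxymethyl)-1-(triethylsilyloxy)cyclobut-1-ene; 4 15-(benzyloxy)pentadecanal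
Product: 8 (2S,3S)-3-(benzyloxymethyl)-2-[15-(benzyloxy)-1-hydroxypentadecyl]cyclobutan-1-one (mixture at the carbinol carbon)
Conditions: TiCl4, CH2Cl2, −78 °C; H2O quench
Reagents that add atoms: none
Why: In this Mukaiyama aldol addition the TiCl4-activated aldehyde is attacked regiospecifically by the enol ether carbon C2, so the C3 stereocentre from step 4 is untouched, and the two new centres (C2, expected anti to the CH2OBn group, and the carbinol carbon) are both erased in steps 6 and 7.

**Step 6**
Reactants: 8 (2S,3S)-3-(benzyloxymethyl)-2-[15-(benzyloxy)-1-hydroxypentadecyl]cyclobutan-1-one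
Product: 10 (S,E)-3-(benzyloxymethyl)-2-[15-(benzyloxy)pentadecylidene]cyclobutan-1-one, via mesylate 9 (not isolated)
Conditions: MsCl, Et3N, CH2Cl2, 0 °C; then DBU, 0 °C → rt
Reagents that add atoms: none
Why: Mesylation of the β-hydroxy ketone and base-induced E1cB elimination (completion of an aldol condensation) should give the conjugated exocyclic enone, whose geometry is of no consequence, and C3 lies outside the enolisable system and keeps its configuration.

**Step 7**
Reactants: 10 (S,E)-3-(benzyloxymethyl)-2-[15-(benzyloxy)pentadecylidene]cyclobutan-1-one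
Product: 12 (2R,3S)-3-(benzyloxymethyl)-2-[15-(benzyloxy)pentadecyl]cyclobutan-1-one, via cis-ketone 11 (not isolated)
Conditions: H2 (1 atm), Pd/C, pyridine, EtOAc, rt; filter; then DBU (cat.), CH2Cl2, rt
Reagents that add atoms: none
Why: Heterogeneous hydrogenation on Pd/C moderated by pyridine, which is known to suppress benzyl ether hydrogenolysis, should add hydrogen anti to the CH2OBn group to give mainly cis-ketone 11, and DBU then epimerises the α-carbon C2 through the enolate to the thermodynamically preferred trans isomer, so the (2R) centre is set relative to C3 under thermodynamic control (residual cis isomer is separated and re-equilibrated).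

**Step 8**
Reactants: 12 (2R,3S)-3-(benzyloxymethyl)-2-[15-(benzyloxy)pentadecyl]cyclobutan-1-one
Product: 14 (4R,5R)-4-(benzyloxymethyl)-5-[15-(benzyloxy)pentadecyl]dihydrofuran-2(3H)-one, via Criegee adduct 13 (not isolated)
Conditions: mCPBA, NaHCO3, CH2Cl2, 0 °C → rt
Reagents that add atoms: m-chloroperoxybenzoic acid, OOC(=O)c1cccc(Cl)c1
Why: The peracid adds to the strained carbonyl of 12 to give the tetrahedral Criegee adduct 13, and the more substituted α-carbon C2 shifts from carbon to the proximal peroxide oxygen with loss of 3-chlorobenzoate, which forms the C5–O1 bond of the lactone. This is the Baeyer–Villiger oxidation, long established for 2-alkylcyclobutanones as a regioselective entry to 5-substituted γ-butyrolactones. The five-membered ring is not closed by a cyclisation but arises by 1,2-shift ring expansion (oxygen insertion into the C1–C2 bond of the ketone), driven by release of cyclobutanone strain. No stereocentre is created: the migrating carbon keeps its configuration and C3 is a spectator, so the trans pair of 12 becomes the (4R,5R) pair of 14. The step needs migration of the secondary carbon C2 in preference to the ring CH2, and the higher migratory aptitude of the more substituted carbon, which better carries the developing positive charge, secures it. The benzyl ethers are inert to buffered peracid at this temperature.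

**Step 9**
Reactants: 14 (4R,5R)-4-(benzyloxymethyl)-5-[15-(benzyloxy)pentadecyl]dihydrofuran-2(3H)-one
Product: 15 (4R,5R)-4-(hydroxymethyl)-5-(15-hydroxypentadecyl)dihydrofuran-2(3H)-one
Conditions: H2 (1 atm), Pd/C, EtOAc, rt
Reagents that add atoms: none
Why: Hydrogenolysis of both benzyl ethers over Pd/C is routine, the saturated lactone is inert to it, and the neutral aprotic medium is chosen to avoid acyl migration to the freed C4 hydroxymethyl group.

**Step 10**
Reactants: 15 (4R,5R)-4-(hydroxymethyl)-5-(15-hydroxypentadecyl)dihydrofuran-2(3H)-one
Product: 16 (2R,3S)-2-(14-carboxytetradecyl)-5-oxotetrahydrofuran-3-carboxylic acid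
Conditions: CrO3, aq. H2SO4, acetone, 0 °C
Reagents that add atoms: water, O (supplies the second oxygen of each new carboxyl group through the aldehyde hydrate)
Why: Jones oxidation takes both primary alcohols through their aldehyde hydrates to carboxylic acids, a standard way from 4-hydroxymethyl-γ-butyrolactones to paraconic acids, and the acidic medium does not epimerise either ring stereocentre.

**Step 11**
Reactants: 16 (2R,3S)-2-(14-carboxytetradecyl)-5-oxotetrahydrofuran-3-carboxylic acid
Product: 17 (2R,3S)-2-(14-carboxytetradecyl)-5-oxotetrahydrofuran-3,4-dicarboxylic acid (epimers at the new malonic carbon)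
Conditions: MeOMgOCO2Me (methyl methoxymagnesium carbonate, 2 M in DMF, excess), 130 °C; then cold aq. HCl
Reagents that add atoms: methyl methoxymagnesium carbonate, COC(=O)O[Mg]OC
Why: In this Stiles carboxylation the reagent carboxylates the lactone α-carbon through a magnesium-chelated enolate–carboxylate, the established activation of paraconic acids for methylenation, while the two existing acids are merely carried as magnesium carboxylates and the trans arrangement of the ring substituents is the thermodynamically favoured one.

**Step 12**
Reactants: 17 (2R,3S)-2-(14-carboxytetradecyl)-5-oxotetrahydrofuran-3,4-dicarboxylic acid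
Product: 19 (2R,3S)-2-(14-carboxytetradecyl)-4-methylene-5-oxotetrahydrofuran-3-carboxylic acid (CNP0222442.1), via Mannich base 18 (not isolated)
Conditions: 37% aq. HCHO, PhNHMe, NaOAc, AcOH, rt
Reagents that add atoms: formaldehyde, C=O
Why: In this decarboxylative Mannich methylenation the malonic-type acid next to the lactone carbonyl condenses with formaldehyde and N-methylaniline to Mannich base 18, which loses CO2 and the amine to form the exocyclic C=CH2 bond without touching the two ring stereocentres.

**Compound list**

1 | ω-pentadecalactone (oxacyclohexadecan-2-one) | O=C1CCCCCCCCCCCCCCO1 | starting material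
2 | pentadecane-1,15-diol | OCCCCCCCCCCCCCCCO | intermediate
3 | 15-(benzyloxy)pentadecan-1-ol | OCCCCCCCCCCCCCCCOCc1ccccc1 | intermediate
4 | 15-(benzyloxy)pentadecanal | O=CCCCCCCCCCCCCCCOCc1ccccc1 | intermediate
5 | 3-(benzyloxymethyl)cyclobutanone | O=C1CC(COCc2ccccc2)C1 | starting material
6 | lithium (S)-3-(benzyloxymethyl)cyclobut-1-en-1-olate (formed in the flask) | C1C(O[Li])=C[C@H]1COCc2ccccc2 | intermediate
7 | (S)-3-(benzyloxymethyl)-1-(triethylsilyloxy)cyclobut-1-ene | C1C(O[Si](CC)(CC)CC)=C[C@H]1COCc2ccccc2 | intermediate
8 | (2S,3S)-3-(benzyloxymethyl)-2-[15-(benzyloxy)-1-hydroxypentadecyl]cyclobutan-1-one, trans, carbinol epimers | C1C(=O)[C@H](C(O)CCCCCCCCCCCCCCOCc2ccccc2)[C@H]1COCc2ccccc2 | intermediate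
9 | methanesulfonate of 8 (formed in the flask) | C1C(=O)[C@H](C(OS(C)(=O)=O)CCCCCCCCCCCCCCOCc2ccccc2)[C@H]1COCc2ccccc2 | intermediate
10 | (S,E)-3-(benzyloxymethyl)-2-[15-(benzyloxy)pentadecylidene]cyclobutan-1-one | C1C(=O)/C(=C/CCCCCCCCCCCCCCOCc2ccccc2)[C@H]1COCc2ccccc2 | intermediate
11 | (2S,3S)-3-(benzyloxymethyl)-2-[15-(benzyloxy)pentadecyl]cyclobutan-1-one, cis (formed in the flask) | C1C(=O)[C@@H](CCCCCCCCCCCCCCCOCc2ccccc2)[C@H]1COCc2ccccc2 | intermediate
12 | (2R,3S)-3-(benzyloxymethyl)-2-[15-(benzyloxy)pentadecyl]cyclobutan-1-one, trans | C1C(=O)[C@H](CCCCCCCCCCCCCCCOCc2ccccc2)[C@H]1COCc2ccccc2 | intermediate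
13 | Criegee adduct of 12 with mCPBA, 1-hydroxycyclobutyl 3-chloroperbenzoate (formed in the flask) | C1C(O)(OOC(=O)c2cccc(Cl)c2)[C@H](CCCCCCCCCCCCCCCOCc2ccccc2)[C@H]1COCc2ccccc2 | intermediate
14 | (4R,5R)-4-(benzyloxymethyl)-5-[15-(benzyloxy)pentadecyl]dihydrofuran-2(3H)-one, trans | C1C(=O)O[C@H](CCCCCCCCCCCCCCCOCc2ccccc2)[C@H]1COCc2ccccc2 | intermediate
15 | (4R,5R)-4-(hydroxymethyl)-5-(15-hydroxypentadecyl)dihydrofuran-2(3H)-one | C1C(=O)O[C@H](CCCCCCCCCCCCCCCO)[C@H]1CO | intermediate
16 | (2R,3S)-2-(14-carboxytetradecyl)-5-oxotetrahydrofuran-3-carboxylic acid | C1C(=O)O[C@H](CCCCCCCCCCCCCCC(=O)O)[C@H]1C(=O)O | intermediate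
17 | (2R,3S)-2-(14-carboxytetradecyl)-5-oxotetrahydrofuran-3,4-dicarboxylic acid, epimers at C4 | OC(=O)C1C(=O)O[C@H](CCCCCCCCCCCCCCC(=O)O)[C@H]1C(=O)O | intermediate
18 | 4-[(N-methylanilino)methyl] derivative of 17 (Mannich base, formed in the flask) | CN(CC1(C(=O)O)C(=O)O[C@H](CCCCCCCCCCCCCCC(=O)O)[C@H]1C(=O)O)c2ccccc2 | intermediate
19 | (2R,3S)-2-(14-carboxytetradecyl)-4-methylene-5-oxotetrahydrofuran-3-carboxylic acid | C=C1C(=O)O[C@H](CCCCCCCCCCCCCCC(=O)O)[C@H]1C(=O)O | target

**Step count and risks**

Total: 12 steps. Longest linear sequence: 11 steps (steps 1–3 from 1, then steps 5–12); the cyclobutanone branch (step 4) joins in step 5.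

Most likely to fail, in order:

1. **Step 4.** Incomplete discrimination between the two enantiotopic α-methylene groups, or proton exchange between enolate and unreacted ketone before silylation, would carry a share of the mirror-image series through every later step. A small shortfall could be met by recrystallising diacid 16. The fallback replaces the chiral base by a covalently bound auxiliary, sets out from 3 and 5, and returns at 12, bypassing steps 4–7.
   - Alcohol 3 is converted with I2, PPh3 and imidazole (CH2Cl2, 0 °C) into 15-(benzyloxy)pentadecyl iodide F1.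
   - Ketone 5 is condensed with SAMP, (S)-1-amino-2-(methoxymethyl)pyrrolidine, to the SAMP hydrazone F2.
   - Deprotonation with LDA (THF, −78 °C) and alkylation with the iodide should give the trans-alkylated hydrazone F3. Material alkylated at the other α-carbon is then a diastereomer and is removed by chromatography at this stage.
   - Cleavage with aqueous oxalic acid in Et2O releases ketone 12.

2. **Step 11.** Carboxylation of the poorly soluble magnesium tricarboxylate at high temperature may be sluggish or reverse on acidification, and prolonged heating may epimerise the carbon bearing the ring carboxyl group. The fallback installs the methylene group before the acids are revealed, sets out from 14, and returns at 19, bypassing steps 9–12.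
   - The lithium enolate of 14 (LiHMDS, THF, −78 °C) is trapped with dimethylmethyleneiminium iodide to give the 3-(dimethylaminomethyl) lactone F4.
   - MeI gives the methiodide F5, and aqueous NaHCO3 eliminates trimethylamine to give the α-methylene lactone bis(benzyl ether) F6.
   - BCl3 (CH2Cl2, −78 °C) cleaves both benzyl ethers without reducing the alkene to give the α-methylene diol F7.
   - Jones oxidation of the diol gives 19.

3. **Step 5.** The Lewis acid may desilylate the strained enol ether or shift its double bond before C–C bond formation (the shift would erode enantiomeric purity), and the β-hydroxy cyclobutanone may revert by retro-aldol cleavage. The fallback replaces the aldol sequence by direct alkylation, sets out from 7, and returns at 12, bypassing steps 5–7.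
   - MeLi (THF, 0 °C) cleaves the Si–O bond of 7 and regenerates lithium enolate 6 regiospecifically.
   - The enolate is alkylated with 15-(benzyloxy)pentadecyl iodide F1 (made from 3 as under step 4) in THF/DMPU, −78 → 0 °C.
   - Brief DBU equilibration gives trans-ketone 12.

**Further compounds**

F1 | step 4 | 15-(benzyloxy)pentadecyl iodide | ICCCCCCCCCCCCCCCOCc1ccccc1
F2 | step 4 | SAMP hydrazone of 3-(benzyloxymethyl)cyclobutanone | COC[C@@H]1CCCN1N=C1CC(COCc2ccccc2)C1
F3 | step 4 | SAMP hydrazone of (2R,3S)-3-(benzyloxymethyl)-2-[15-(benzyloxy)pentadecyl]cyclobutan-1-one | C1C(=NN2CCC[C@H]2COC)[C@H](CCCCCCCCCCCCCCCOCc3ccccc3)[C@H]1COCc3ccccc3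
F4 | step 11 | (4R,5R)-4-(benzyloxymethyl)-5-[15-(benzyloxy)pentadecyl]-3-(dimethylaminomethyl)dihydrofuran-2(3H)-one | CN(C)CC1C(=O)O[C@H](CCCCCCCCCCCCCCCOCc2ccccc2)[C@H]1COCc2ccccc2
F5 | step 11 | methiodide of F4 | C[N+](C)(C)CC1C(=O)O[C@H](CCCCCCCCCCCCCCCOCc2ccccc2)[C@H]1COCc2ccccc2.[I-]
F6 | step 11 | (4R,5R)-4-(benzyloxymethyl)-5-[15-(benzyloxy)pentadecyl]-3-methylenedihydrofuran-2(3H)-one | C=C1C(=O)O[C@H](CCCCCCCCCCCCCCCOCc2ccccc2)[C@H]1COCc2ccccc2
F7 | step 11 | (4R,5R)-4-(hydroxymethyl)-5-(15-hydroxypentadecyl)-3-methylenedihydrofuran-2(3H)-one | C=C1C(=O)O[C@H](CCCCCCCCCCCCCCCO)[C@H]1CO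
F0 | step 5 | none | none
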